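The route rests on cutting the O1–C8a ether bond of the pyranone ring (ring C). Ring A is hexasubstituted, yet a 2,4-dioxygenated 3,5-dimethoxyacetophenone, two steps from acetosyringone, already carries every ring-A substituent except O1. The carbon that becomes C8a is its only aromatic C–H, ortho to the future C8 methoxy and para to the future C6 methoxy group. The key step oxidises the derived diaryl 1,3-diketone, 1-[2,4-bis(benzyloxy)-3,5-dimethoxyphenyl]-3-(2,3-dimethoxyphenyl)propane-1,3-dione, at an anode so that its enol oxygen bonds to that C–H carbon. This closes ring C and completes the flavone skeleton in one operation.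

Key step: step 4

Remark (assumption): the target has no stereocentre and no configurationally stable axis, so it is achiral and no stereocontrol is needed; no step of the route creates a stereocentre.

Step 1
Reactants: 1 acetosyringone [1-(4-hydroxy-3,5-dimethoxyphenyl)ethan-1-one]
Product: 4 1-(2,4-dihydroxy-3,5-dimethoxyphenyl)ethan-1-one, via aryl trifluoroacetate 2 (not isolated), via bis(trifluoroacetate) 3 (not isolated)
Conditions: Pd(OAc)2 (10 mol%), K2S2O8, TFA/TFAA (9:1), 50 °C; then H2O/THF, rt
Reagents that add atoms: trifluoroacetic acid, OC(=O)C(F)(F)F (source of the new phenolic oxygen); trifluoroacetic anhydride, O=C(OC(=O)C(F)(F)F)C(F)(F)F (trifluoroacetyl groups of 2 and 3 only, lost on work-up)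
Why: Ketone-directed Pd(II)-catalysed ortho C–H hydroxylation: TFAA first masks the free phenol as the electron-poor trifluoroacetate 2, the acetyl oxygen directs cyclopalladation at one of the two equivalent ortho C–H bonds, persulfate oxidises the palladacycle and C–O reductive elimination should give aryl trifluoroacetate 3, which water cleaves to the dihydroxy ketone, the ester on the new oxygen guarding against a second oxygenation.

Step 2
Reactants: 4 1-(2,4-dihydroxy-3,5-dimethoxyphenyl)ethan-1-one
Product: 5 1-[2,4-bis(benzyloxy)-3,5-dimethoxyphenyl]ethan-1-one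
Conditions: BnBr (2.5 equiv), K2CO3, n-Bu4NI (cat.), DMF, 70 °C
Reagents that add atoms: benzyl bromide, BrCc1ccccc1
Why: Williamson ether synthesis, in which both phenoxides (the chelated 2-OH needs the warm polar medium) should be O-benzylated; the benzyl ethers are stable to the base of step 3 and to acid formed at the anode in step 4, and both leave in one neutral hydrogenolysis.

Step 3
Reactants: 5 1-[2,4-bis(benzyloxy)-3,5-dimethoxyphenyl]ethan-1-one; 6 methyl 2,3-dimethoxybenzoate
Product: 7 1-[2,4-bis(benzyloxy)-3,5-dimethoxyphenyl]-3-(2,3-dimethoxyphenyl)propane-1,3-dione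
Conditions: NaH (3 equiv), THF, reflux; then aq. HCl
Reagents that add atoms: none
Why: Crossed Claisen condensation, in which only ketone 5 can enolise because ester 6 has no α-hydrogen, and irreversible deprotonation of the 1,3-diketone formed should drive the acyl transfer to completion; 7 is expected to exist largely as its chelated enol.

Step 4
Reactants: 7 1-[2,4-bis(benzyloxy)-3,5-dimethoxyphenyl]-3-(2,3-dimethoxyphenyl)propane-1,3-dione
Product: 8 5,7-bis(benzyloxy)-6,8-dimethoxy-2-(2,3-dimethoxyphenyl)-4H-chromen-4-one
Conditions: undivided cell, graphite anode, Pt cathode, constant current at low current density (about 2 F/mol), n-Bu4NPF6 (0.1 M), HFIP/CH2Cl2, rt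
Reagents that add atoms: none
Why: Proposed new method: anodic removal of one electron from the most electron-rich π-system of 7, the tetra-alkoxy ring A, should give an arene radical cation; the enol oxygen on the carbon bearing the dimethoxyphenyl group adds to the only hydrogen-bearing ring-A carbon (ortho to the ketone, the future C8a), and loss of the O–H proton, a second electron transfer and loss of the ring proton restore aromaticity while the cathode reduces the released protons to hydrogen. The closest known reaction types are anodic dehydrogenative C–O lactonisation of biaryl-2-carboxylic acids, oxidative closure of 2-hydroxybenzophenones to xanthones and iron(III)-mediated closure of electron-rich α-aryl ketones to benzofurans through the enol oxygen, none of which joins a diketone enol oxygen to an arene C–H to make a chromone. Ring C closes as a six-membered ring by attack at the carbon ortho to the acyl group (6-endo with respect to the C4a–C8a bond of ring A) rather than by 5-exo spiro attack at C4a, because the hole density of the radical cation lies on the oxygen-bearing carbons and on the C–H carbon para to a methoxy group, not on the acyl-bearing carbon. No stereocentre is formed. The selectivity needed is attack at the C–H carbon rather than ipso attack at the benzyloxy-bearing ortho carbon or oxidation of ring B: the C–H carbon is unhindered and lies ortho and para to the two methoxy groups, only its adduct can aromatise irreversibly by proton loss whereas ipso addition is reversible, and ring B with two alkoxy groups and an acyl group should oxidise at a higher potential. Non-nucleophilic, radical-cation-stabilising HFIP, a low current density and a limited charge are chosen to suppress solvent capture at alkoxy-bearing carbons, benzylic oxidation and over-oxidation of 8.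

Step 5
Reactants: 8 5,7-bis(benzyloxy)-6,8-dimethoxy-2-(2,3-dimethoxyphenyl)-4H-chromen-4-one
Product: 9 5,7-dihydroxy-6,8-dimethoxy-2-(2,3-dimethoxyphenyl)-4H-chromen-4-one (5,7-dihydroxy-6,8,2',3'-tetramethoxyflavone)
Conditions: H2 (1 atm), 10% Pd/C, EtOAc/MeOH, rt
Reagents that add atoms: none
Why: Catalytic hydrogenolysis of the two aryl benzyl ethers; the chromone C2–C3 double bond, the carbonyl and the four aryl methyl ethers should be inert under one atmosphere of hydrogen at room temperature, and the reaction is stopped once both benzyl groups are gone.

Compound list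
1 | acetosyringone, 1-(4-hydroxy-3,5-dimethoxyphenyl)ethan-1-one | COc1cc(C(C)=O)cc(OC)c1O | starting material
2 | 4-acetyl-2,6-dimethoxyphenyl trifluoroacetate (formed in the flask, not isolated) | CC(=O)c1cc(OC)c(OC(=O)C(F)(F)F)c(OC)c1 | intermediate
3 | 4-acetyl-2,6-dimethoxy-1,3-phenylene bis(trifluoroacetate) (formed in the flask, not isolated) | CC(=O)c1cc(OC)c(OC(=O)C(F)(F)F)c(OC)c1OC(=O)C(F)(F)F | intermediate
4 | 1-(2,4-dihydroxy-3,5-dimethoxyphenyl)ethan-1-one | CC(=O)c1cc(OC)c(O)c(OC)c1O | intermediate
5 | 1-[2,4-bis(benzyloxy)-3,5-dimethoxyphenyl]ethan-1-one | CC(=O)c1cc(OC)c(OCc2ccccc2)c(OC)c1OCc1ccccc1 | intermediate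
6 | methyl 2,3-dimethoxybenzoate | COC(=O)c1cccc(OC)c1OC | starting material
7 | 1-[2,4-bis(benzyloxy)-3,5-dimethoxyphenyl]-3-(2,3-dimethoxyphenyl)propane-1,3-dione | COc1cccc(C(=O)CC(=O)c2cc(OC)c(OCc3ccccc3)c(OC)c2OCc2ccccc2)c1OC | intermediate
8 | 5,7-bis(benzyloxy)-6,8-dimethoxy-2-(2,3-dimethoxyphenyl)-4H-chromen-4-one | COc1cccc(-c2cc(=O)c3c(OCc4ccccc4)c(OC)c(OCc4ccccc4)c(OC)c3o2)c1OC | intermediate
9 | 5,7-dihydroxy-6,8-dimethoxy-2-(2,3-dimethoxyphenyl)-4H-chromen-4-one (5,7-dihydroxy-6,8,2',3'-tetramethoxyflavone) | COc1cccc(-c2cc(=O)c3c(O)c(OC)c(O)c(OC)c3o2)c1OC | target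

Total step count: 5
Longest linear sequence: 5 steps (1 → 4 → 5 → 7 → 8 → 9)

Steps most likely to fail

Step 4 (anodic ring closure). The enol oxygen or an adventitious nucleophile may add ipso at an alkoxy-bearing carbon and lead on to quinone-ketal-type products. A benzylic C–H may be oxidised with loss of a benzyl group, or the radical cation may oligomerise or the product over-oxidise before cyclisation is complete. The fallback uses known chemistry, sets out from 5 and returns to the route at 8. The lone ring C–H of 5 is brominated with NBS in MeCN at rt (nuclear bromination of a polyalkoxyarene) to give 1-[2,4-bis(benzyloxy)-6-bromo-3,5-dimethoxyphenyl]ethan-1-one F1. Claisen condensation of F1 with 6 under the conditions of step 3 gives 1-[2,4-bis(benzyloxy)-6-bromo-3,5-dimethoxyphenyl]-3-(2,3-dimethoxyphenyl)propane-1,3-dione F2. Copper-catalysed intramolecular O-arylation of its enolate (CuI, 1,10-phenanthroline, K2CO3, DMF, 100 °C), an Ullmann-type closure known for 1-(2-haloaryl)-1,3-diketones, then forms the same O1–C8a bond and gives 8.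

Step 1 (directed hydroxylation). Cyclopalladation may be slow at a C–H flanked by the acetyl and a methoxy group, and undirected oxidation of the electron-rich ring by persulfate may compete. The fallback sets out from 1 and returns at 4. Ring bromination of 1 (NBS, MeCN, 0 °C to rt, acid-free to disfavour side-chain bromination) gives 1-(2-bromo-4-hydroxy-3,5-dimethoxyphenyl)ethan-1-one F3. Copper-catalysed hydroxylation of the aryl bromide, assisted by the ortho carbonyl group (CuI, 1,10-phenanthroline, KOH, DMSO/H2O, 100 °C, acidic work-up), should then give 4.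

Step 3 (Claisen condensation). Acyl transfer to the ortho-substituted ester may be slow, so that self-condensation of 5 or incomplete conversion competes. The fallback sets out from 5 and returns at 7. The lithium enolate of 5 (LiHMDS, THF, −78 °C) is added to 2,3-dimethoxybenzaldehyde (purchased reagent, COc1cccc(C=O)c1OC) in an aldol addition to give racemic 1-[2,4-bis(benzyloxy)-3,5-dimethoxyphenyl]-3-(2,3-dimethoxyphenyl)-3-hydroxypropan-1-one F4. Dess–Martin oxidation of this β-hydroxy ketone (CH2Cl2, rt) should give 7 and removes the transient stereocentre.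

Further compounds
F1 | step 4 | 1-[2,4-bis(benzyloxy)-6-bromo-3,5-dimethoxyphenyl]ethan-1-one | CC(=O)c1c(Br)c(OC)c(OCc2ccccc2)c(OC)c1OCc1ccccc1
F2 | step 4 | 1-[2,4-bis(benzyloxy)-6-bromo-3,5-dimethoxyphenyl]-3-(2,3-dimethoxyphenyl)propane-1,3-dione | COc1cccc(C(=O)CC(=O)c2c(Br)c(OC)c(OCc3ccccc3)c(OC)c2OCc2ccccc2)c1OC
F3 | step 1 | 1-(2-bromo-4-hydroxy-3,5-dimethoxyphenyl)ethan-1-one | CC(=O)c1cc(OC)c(O)c(OC)c1Br
F4 | step 3 | rac-1-[2,4-bis(benzyloxy)-3,5-dimethoxyphenyl]-3-(2,3-dimethoxyphenyl)-3-hydroxypropan-1-one | COc1cccc(C(O)CC(=O)c2cc(OC)c(OCc3ccccc3)c(OC)c2OCc2ccccc2)c1OC
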